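The numbers in the tables come from a simulation from invented constants, and the scatter is random.

Count the turnovers, the chair said. Before the meeting lay Saturday's run, the new flasks and the questions.

| flask | starting material | second substrate | free enzyme | remark | time |
|---|---|---|---|---|---|
| Saturday's | 0.055 M | 0.075 M | 5 µM | run made earlier |  |
| beta | 0.15 M | 0.0750 M | 20 µM |  | 6.0 min |
| epsilon | 0.050 M | 0.0750 M | 5.0 µM |  | 6.0 min |
| theta | 0.050 M | 0.0500 M | 5.0 µM |  | 6.0 min |
| delta | 0.20 M | 0.0750 M | 10 µM |  | 6.0 min |
| gamma | 0.050 M | 0.0200 M | 1.5 µM |  | 6.0 min |
| eta | 0.050 M | 0.0750 M | 1.2 µM |  | 6.0 min |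

Saturday's run (percent of the starting material charged): time / min: target / % = 0.250: 9; 0.417: 16; 0.667: 18; 1.00: 28; 1.50: 42; 2.50: 61; 4.00: 79

(standard deviation of a reading: 1.5 percentage points)

- all flasks from highest to lowest amount of target, in percent of the starting material charged, at 6.0 min (beta / epsilon / theta / delta / gamma / eta)
- the same order at 40 s (beta / epsilon / theta / delta / gamma / eta)
- the amount of target, in percent of the starting material charged of the flask you put first, at 6.0 min
- the amount of target, in percent of the starting material charged of the flask you put last, at 6.0 min

- no earlier run changes the charge of free enzyme; that part of a forecast is a guess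

I, as secretary, entered my own reckoning first. Saturday's 42% of the charge at 1.50 min, multiplied by starting material per enzyme and divided by the time, gives 3080 min⁻¹: the count rate, turnovers of each enzyme per minute (the turnover frequency). The reading at 1.00 min gives 3080 min⁻¹, both with a scatter of 1.5 percentage points. Between 2.50 min and 4.00 min the rate was lower than that, at 1320 min⁻¹, but both substrates had fallen by then, so the run cannot say which one slowed it. Carrying the rate to another enzyme charge is a guess.

At that rate each enzyme makes 2050 turnovers in 40 s. That is 27.4% of the charge in beta, 20.5% in epsilon and 10.3% in delta. In 6.0 min the count is 18500, more than the 10000 that epsilon's charge asks for. In gamma, second substrate is the limiting reagent and allows 13300 turnovers, fewer than the count, or 40.0% of the starting material. I gave that as an upper figure, since gamma holds 26.7% of Saturday's second substrate, and no rate was read there.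

The forecaster held that “Saturday's run is first order in starting material”. The forecast ordered the flasks epsilon > theta > beta > eta > delta > gamma at 6.0 min and beta > delta > epsilon > theta > gamma > eta at 40 s, with delta at 34, where I had 10.3%. It gave 89% (84% to 93%) for the first flask and 35% (27% to 39%) for the last.

The flasks gave epsilon > theta > beta > eta > delta > gamma at 6.0 min, from 86.8% in epsilon to 25.0% in gamma, which puts the forecast's last figure 10 points too high. At 40 s they gave beta > epsilon > theta > delta > eta > gamma, with beta at 25.8%, epsilon at 20.3% and delta at 10.6%.

    second complex → free enzyme + target (k = 120 s⁻¹)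
    starting material + free enzyme ⇌ first complex (K = 55.0 M⁻¹, k = 5.50 × 10⁵ M⁻¹ s⁻¹)
    starting material ⇌ dormant form (K = 1.30, k = 0.00220 s⁻¹)
    first complex ⇌ loaded enzyme + first product (K = 0.150 M, k = 220 s⁻¹)
    second substrate + loaded enzyme ⇌ second complex (K = 26.0 M⁻¹, k = 3.50 × 10⁵ M⁻¹ s⁻¹)

Gamma has not come to rest. Its 3.77% at 0.667 min counts 1260 turnovers, fewer than the 2050 of the count. Its 25.0% at 6.0 min counts 8350, fewer than the 13300 its second substrate allows, with 37% of that substrate still there. At ten times the time gamma stands at 40.0%, about its cap. Epsilon also moves, from 86.8% at 6.0 min to 99.9% at 60.0 min, while its dormant form falls from 12.6% at 6.00 min to 0.0763% at 60.0 min. Delta, with 0.477% of its second substrate left at 6.00 min, goes from 37.3% at 6.00 min to 37.5% at 60.0 min.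

Epsilon's recipe with 0.020 M of starting material asks 4000 turnovers of each enzyme, fewer than the 18500 of the count, so the count sets no cap short of the charge. That flask gives 93.6% target at 6.0 min, with 0.20% of the starting material left and 6.19% as dormant form.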